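**Plan**

Locants: C1 = ring carbon bearing the ester, C2(Me)=C3, C4 = free carbinol, C5 = CMe2, C6–C8 = CH2, C9(Me)=C10, C11 = CH2. The retrosynthesis cuts the ester C–O bond, then ring bond C1–C2, then C8–C9 (sp3–sp2), then the C9=C10 alkene, then C3–C4.
Enabling feature: in the eleven-membered ring the Z alkene C2=C3 holds C1 and C4 on the same side (a cis-2-ene-1,4-diol unit). C2 can therefore be an alkenyl nucleophile whose Z iodide comes from hydroxyl-directed trans-hydroalumination of a C4 propargylic alcohol, and C1 an aldehyde carbon.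
Forward: the alkynol (C2–C8) is made from 2,2-dimethylpent-4-enal and the Z iodoalkene (C9–C11, C1) by Stork–Zhao olefination. B-alkyl Suzuki coupling joins C8–C9, Red-Al/iodine installs the C2 iodide, and the only ring is closed last at C1–C2 by an intramolecular Nozaki–Hiyama–Kishi reaction, followed by esterification and desilylation.
Stereochemistry: C4 comes from Noyori transfer hydrogenation of an ynone, and C1 from 1,4-induction by C4 across the Z alkene during ring closure. Both Z alkenes come from stereodefined iodoalkenes that react with retention.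

Key step: step 10

Remark: the 1,4-induction in step 10 is assumed, on conformational grounds only, to favour the 1S epimer; the first fallback covers the opposite outcome.

**Route**

Step 1
Reactants: 1 2,2-dimethylpent-4-enal; 2 prop-1-yn-1-ylmagnesium bromide
Product: 3 rac-5,5-dimethyloct-7-en-2-yn-4-ol
Conditions: THF, −78 °C to 0 °C
Reagents that add atoms: none
Why: Grignard addition of the alkynylmagnesium halide to a non-enolisable α-quaternary aldehyde is clean 1,2-addition; the carbinol forms as a racemate, which does not matter because step 2 removes it.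

Step 2
Reactants: 3 rac-5,5-dimethyloct-7-en-2-yn-4-ol
Product: 4 5,5-dimethyloct-7-en-2-yn-4-one
Conditions: Dess–Martin periodinane, CH2Cl2, 0 °C to rt
Reagents that add atoms: none
Why: Dess–Martin oxidation converts the secondary propargylic alcohol to the ynone under neutral conditions that spare the terminal alkene, and nothing can epimerise because the α-carbon is quaternary.

Step 3
Reactants: 4 5,5-dimethyloct-7-en-2-yn-4-one
Product: 5 (4R)-5,5-dimethyloct-7-en-2-yn-4-ol
Conditions: Ru(p-cymene)[(R,R)-TsNCH(Ph)CH(Ph)NH] (2 mol %), i-PrOH, rt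
Reagents that add atoms: none
Why: Noyori asymmetric transfer hydrogenation of an alkynyl ketone distinguishes the slim alkynyl group from the tertiary alkyl group in the outer-sphere hydride transfer, and the (R,R)-catalyst should set the 4R carbinol (the mirror image of the sense in which the (S,S)-catalyst reduces alkynyl methyl ketones to (S)-alcohols) without touching alkyne or alkene.

Step 4
Reactants: 6 ethyltriphenylphosphonium iodide; 7 3-[(tert-butyldimethylsilyl)oxy]propanal
Product: 11 tert-butyl{[(3Z)-4-iodopent-3-en-1-yl]oxy}dimethylsilane, via ethylidenetriphenylphosphorane 8 (not isolated), via (1-iodoethyl)triphenylphosphonium iodide 9 (not isolated), via (1-iodoethylidene)triphenylphosphorane 10 (not isolated)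
Conditions: 6, n-BuLi, THF, rt; I2, −78 °C; NaN(SiMe3)2, −20 °C; then 7, −78 °C to −20 °C
Reagents that add atoms: iodine, [I][I]
Why: Stork–Zhao olefination, in which the ethylidene ylide is iodinated, deprotonated to the α-iodo ylide and condensed with the aldehyde in a kinetically controlled Wittig reaction that places iodine cis to the chain, giving the (Z)-2-iodoalk-2-ene.

Step 5
Reactants: 5 (4R)-5,5-dimethyloct-7-en-2-yn-4-ol; 11 tert-butyl{[(3Z)-4-iodopent-3-en-1-yl]oxy}dimethylsilane
Product: 13 (4R,9Z)-12-[(tert-butyldimethylsilyl)oxy]-5,5,9-trimethyldodec-9-en-2-yn-4-ol, via B-alkyl-9-BBN O-borinate 12 (not isolated)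
Conditions: 9-BBN (2.2 equiv), THF, 0 °C to rt; then 11, PdCl2(dppf) (5 mol %), AsPh3, Cs2CO3, DMF/H2O, rt
Reagents that add atoms: none
Why: 9-BBN hydroborates the monosubstituted alkene at its terminus much faster than the hindered internal alkyne (one equivalent is taken up by the hydroxyl), and the B-alkyl Suzuki–Miyaura coupling proceeds with retention at the iodoalkene, so the Z C9=C10 alkene of the target is fixed here.

Step 6
Reactants: 13 (4R,9Z)-12-[(tert-butyldimethylsilyl)oxy]-5,5,9-trimethyldodec-9-en-2-yn-4-ol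
Product: 15 (2Z,4S,9Z)-12-[(tert-butyldimethylsilyl)oxy]-2-iodo-5,5,9-trimethyldodeca-2,9-dien-4-ol, via cyclic sodium alkenylalanate 14 (not isolated)
Conditions: NaAlH2(OCH2CH2OCH3)2 (Red-Al, 1.5 equiv), THF, 0 °C to rt; then I2, THF, −78 °C to 0 °C
Reagents that add atoms: iodine, [I][I]
Why: Hydroxyl-directed trans-hydroalumination of the propargylic alcohol delivers hydride to the proximal alkyne carbon and leaves aluminium on the distal one inside a five-membered oxa-aluminacycle, and iodinolysis with retention gives the Z iodoalkene with iodine cis to the carbinol carbon (the descriptor changes from 4R to 4S only because the alkyne becomes an alkene).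

Step 7
Reactants: 15 (2Z,4S,9Z)-12-[(tert-butyldimethylsilyl)oxy]-2-iodo-5,5,9-trimethyldodeca-2,9-dien-4-ol
Product: 16 (2Z,4S,9Z)-4,12-bis[(tert-butyldimethylsilyl)oxy]-2-iodo-5,5,9-trimethyldodeca-2,9-diene
Conditions: TBSOTf, 2,6-lutidine, CH2Cl2, 0 °C to rt
Reagents that add atoms: tert-butyldimethylsilyl trifluoromethanesulfonate, CC(C)(C)[Si](C)(C)OS(=O)(=O)C(F)(F)F
Why: A silyl triflate with 2,6-lutidine silylates even a neopentylic secondary allylic alcohol, masking this oxygen so that only the hydroxyl formed in the ring closure can later be acylated.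

Step 8
Reactants: 16 (2Z,4S,9Z)-4,12-bis[(tert-butyldimethylsilyl)oxy]-2-iodo-5,5,9-trimethyldodeca-2,9-diene
Product: 17 (3Z,9S,10Z)-9-[(tert-butyldimethylsilyl)oxy]-11-iodo-4,8,8-trimethyldodeca-3,10-dien-1-ol
Conditions: HF·pyridine, pyridine, THF, 0 °C
Reagents that add atoms: none
Why: Buffered HF·pyridine cleaves the unhindered primary silyl ether far faster than the secondary one shielded by the adjacent quaternary carbon (selective desilylation).

Step 9
Reactants: 17 (3Z,9S,10Z)-9-[(tert-butyldimethylsilyl)oxy]-11-iodo-4,8,8-trimethyldodeca-3,10-dien-1-ol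
Product: 18 (3Z,9S,10Z)-9-[(tert-butyldimethylsilyl)oxy]-11-iodo-4,8,8-trimethyldodeca-3,10-dienal
Conditions: Dess–Martin periodinane, pyridine, CH2Cl2, 0 °C; crude aldehyde used at once
Reagents that add atoms: none
Why: Dess–Martin oxidation buffered with pyridine gives the β,γ-unsaturated aldehyde without acid or base strong enough to move the Z alkene into conjugation.

Step 10
Reactants: 18 (3Z,9S,10Z)-9-[(tert-butyldimethylsilyl)oxy]-11-iodo-4,8,8-trimethyldodeca-3,10-dienal
Product: 20 (1S,2Z,4S,9Z)-4-[(tert-butyldimethylsilyl)oxy]-2,5,5,9-tetramethylcycloundeca-2,9-dien-1-ol, via alkenylchromium dichloride 19 (not isolated)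
Conditions: CrCl2 (12 equiv), NiCl2 (0.1 equiv), degassed DMSO/THF (3:1), rt, 0.003 M, 18 added over 12 h
Reagents that add atoms: none
Why: Zerovalent nickel, formed in the flask from NiCl2 and CrCl2, inserts into the C–I bond of 18 and passes the alkenyl group to trivalent chromium to give 19, which adds to the tethered aldehyde through a chromium-bound carbonyl; the closest known reaction type is the Nozaki–Hiyama–Kishi macrocyclisation of an iodoalkene onto an aldehyde. The eleven-membered carbocycle closes in an 11-exo-trig mode at C1–C2, and the alkenyl–metal bond reacts with retention, so the Z geometry installed in step 6 becomes the Z C2=C3 ring alkene. The new C1 stereocenter is controlled by C4 across that Z alkene: allylic 1,3-strain holds the C4–H in the alkene plane, the silyloxy group and the C5 tether occupy opposite faces, the tether should deliver the aldehyde from its own face, and the aldehyde should react with its hydrogen turned inward and its chromium-bound oxygen outward, which places both oxygens on the face opposite the ring and corresponds to 1S. The step needs chemoselectivity for the aldehyde (organochromium reagents leave silyl ethers and alkenes alone), cyclisation over oligomerisation (high dilution and slow addition, helped by the two Z alkenes and the gem-dimethyl group that fold the chain), and survival of the β,γ-unsaturated aldehyde, which the non-basic room-temperature medium should allow.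

Step 11
Reactants: 21 4-hydroxybenzoic acid
Product: 23 4-[(tert-butyldimethylsilyl)oxy]benzoic acid, via silyl ester 22 (not isolated)
Conditions: TBSCl (2.5 equiv), imidazole, DMF, rt; then AcOH/THF/H2O, rt
Reagents that add atoms: tert-butyldimethylsilyl chloride, CC(C)(C)[Si](C)(C)Cl
Why: Both acidic hydroxyls are silylated and the far more labile silyl ester is then hydrolysed selectively, leaving the phenol protected so that the acid cannot oligomerise in step 12.

Step 12
Reactants: 20 (1S,2Z,4S,9Z)-4-[(tert-butyldimethylsilyl)oxy]-2,5,5,9-tetramethylcycloundeca-2,9-dien-1-ol; 23 4-[(tert-butyldimethylsilyl)oxy]benzoic acid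
Product: 24 (1S,2Z,4S,9Z)-4-[(tert-butyldimethylsilyl)oxy]-2,5,5,9-tetramethylcycloundeca-2,9-dien-1-yl 4-[(tert-butyldimethylsilyl)oxy]benzoate
Conditions: DCC, DMAP, CH2Cl2, 0 °C to rt
Reagents that add atoms: none
Why: Steglich esterification acylates the only free hydroxyl through the N-acylpyridinium intermediate without touching the C1–O bond, so the 1S configuration is retained.

Step 13
Reactants: 24 (1S,2Z,4S,9Z)-4-[(tert-butyldimethylsilyl)oxy]-2,5,5,9-tetramethylcycloundeca-2,9-dien-1-yl 4-[(tert-butyldimethylsilyl)oxy]benzoate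
Product: 25 (1S,2Z,4S,9Z)-4-hydroxy-2,5,5,9-tetramethylcycloundeca-2,9-dien-1-yl 4-hydroxybenzoate
Conditions: HF·pyridine, pyridine, THF, 0 °C to rt
Reagents that add atoms: none
Why: HF·pyridine removes the aryl and the hindered alkyl silyl ether in one operation under mildly acidic conditions in which the benzoate should neither hydrolyse nor migrate to the C4 oxygen.

**Compound list**

1 | 2,2-dimethylpent-4-enal | C=CCC(C)(C)C=O | starting material
2 | prop-1-yn-1-ylmagnesium bromide | CC#C[Mg]Br | starting material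
3 | rac-5,5-dimethyloct-7-en-2-yn-4-ol | CC#CC(O)C(C)(C)CC=C | intermediate
4 | 5,5-dimethyloct-7-en-2-yn-4-one | CC#CC(=O)C(C)(C)CC=C | intermediate
5 | (4R)-5,5-dimethyloct-7-en-2-yn-4-ol | CC#C[C@H](O)C(C)(C)CC=C | intermediate
6 | ethyltriphenylphosphonium iodide | CC[P+](c1ccccc1)(c1ccccc1)c1ccccc1.[I-] | starting material
7 | 3-[(tert-butyldimethylsilyl)oxy]propanal | CC(C)(C)[Si](C)(C)OCCC=O | starting material
8 | ethylidenetriphenylphosphorane | CC=P(c1ccccc1)(c1ccccc1)c1ccccc1 | intermediate
9 | (1-iodoethyl)triphenylphosphonium iodide | CC(I)[P+](c1ccccc1)(c1ccccc1)c1ccccc1.[I-] | intermediate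
10 | (1-iodoethylidene)triphenylphosphorane | CC(I)=P(c1ccccc1)(c1ccccc1)c1ccccc1 | intermediate
11 | tert-butyl{[(3Z)-4-iodopent-3-en-1-yl]oxy}dimethylsilane | C/C(I)=C/CCO[Si](C)(C)C(C)(C)C | intermediate
12 | 9-{(5R)-5-[(9-borabicyclo[3.3.1]nonan-9-yl)oxy]-4,4-dimethyloct-6-yn-1-yl}-9-borabicyclo[3.3.1]nonane | CC#C[C@H](OB1C2CCCC1CCC2)C(C)(C)CCCB1C2CCCC1CCC2 | intermediate
13 | (4R,9Z)-12-[(tert-butyldimethylsilyl)oxy]-5,5,9-trimethyldodec-9-en-2-yn-4-ol | CC#C[C@H](O)C(C)(C)CCC/C(C)=C\CCO[Si](C)(C)C(C)(C)C | intermediate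
14 | cyclic sodium alkenylalanate of 13 (five-membered ring Al–O–C4–C3=C2, aluminium on the methyl-bearing carbon C2 and carrying two 2-methoxyethoxy groups) | CC1=C[C@H](O[Al-]1(OCCOC)OCCOC)C(C)(C)CCC/C(C)=C\CCO[Si](C)(C)C(C)(C)C.[Na+] | intermediate
15 | (2Z,4S,9Z)-12-[(tert-butyldimethylsilyl)oxy]-2-iodo-5,5,9-trimethyldodeca-2,9-dien-4-ol | C/C(I)=C/[C@H](O)C(C)(C)CCC/C(C)=C\CCO[Si](C)(C)C(C)(C)C | intermediate
16 | (2Z,4S,9Z)-4,12-bis[(tert-butyldimethylsilyl)oxy]-2-iodo-5,5,9-trimethyldodeca-2,9-diene | C/C(I)=C/[C@H](O[Si](C)(C)C(C)(C)C)C(C)(C)CCC/C(C)=C\CCO[Si](C)(C)C(C)(C)C | intermediate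
17 | (3Z,9S,10Z)-9-[(tert-butyldimethylsilyl)oxy]-11-iodo-4,8,8-trimethyldodeca-3,10-dien-1-ol | C/C(I)=C/[C@H](O[Si](C)(C)C(C)(C)C)C(C)(C)CCC/C(C)=C\CCO | intermediate
18 | (3Z,9S,10Z)-9-[(tert-butyldimethylsilyl)oxy]-11-iodo-4,8,8-trimethyldodeca-3,10-dienal | C/C(I)=C/[C@H](O[Si](C)(C)C(C)(C)C)C(C)(C)CCC/C(C)=C\CC=O | intermediate
19 | alkenylchromium dichloride derived from 18 (CrCl2 group in place of iodine, Z geometry retained, trivalent chromium) | C/C([Cr](Cl)Cl)=C/[C@H](O[Si](C)(C)C(C)(C)C)C(C)(C)CCC/C(C)=C\CC=O | intermediate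
20 | (1S,2Z,4S,9Z)-4-[(tert-butyldimethylsilyl)oxy]-2,5,5,9-tetramethylcycloundeca-2,9-dien-1-ol | C/C1=C/C[C@H](O)/C(C)=C\[C@H](O[Si](C)(C)C(C)(C)C)C(C)(C)CCC1 | intermediate
21 | 4-hydroxybenzoic acid | OC(=O)c1ccc(O)cc1 | starting material
22 | tert-butyldimethylsilyl 4-[(tert-butyldimethylsilyl)oxy]benzoate | CC(C)(C)[Si](C)(C)OC(=O)c1ccc(O[Si](C)(C)C(C)(C)C)cc1 | intermediate
23 | 4-[(tert-butyldimethylsilyl)oxy]benzoic acid | CC(C)(C)[Si](C)(C)Oc1ccc(cc1)C(O)=O | intermediate
24 | (1S,2Z,4S,9Z)-4-[(tert-butyldimethylsilyl)oxy]-2,5,5,9-tetramethylcycloundeca-2,9-dien-1-yl 4-[(tert-butyldimethylsilyl)oxy]benzoate | C/C1=C/C[C@H](OC(=O)c2ccc(O[Si](C)(C)C(C)(C)C)cc2)/C(C)=C\[C@H](O[Si](C)(C)C(C)(C)C)C(C)(C)CCC1 | intermediate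
25 | (1S,2Z,4S,9Z)-4-hydroxy-2,5,5,9-tetramethylcycloundeca-2,9-dien-1-yl 4-hydroxybenzoate | C/C1=C/C[C@H](OC(=O)c2ccc(O)cc2)/C(C)=C\[C@H](O)C(C)(C)CCC1 | target

**Count and risks**

Total step count: 13. Longest linear sequence: 11 steps (1, 2, 3, 5, 6, 7, 8, 9, 10, 12, 13).

The three steps most likely to fail:

1. Step 10. The facial selectivity at the aldehyde during ring closure may be poor or reversed, because the 1,4-induction rests on a conformational argument only; oligomerisation and drift of the β,γ-alkene into conjugation are secondary risks. The fallback sets out from 18 and comes back at 24. The cyclisation is run as described and the epimers are separated. The 1S alcohol 20 goes on through step 12. The epimer (1R,2Z,4S,9Z)-4-[(tert-butyldimethylsilyl)oxy]-2,5,5,9-tetramethylcycloundeca-2,9-dien-1-ol F1 is esterified with 23 under Mitsunobu conditions (PPh3, diisopropyl azodicarboxylate, toluene, 0 °C), which should invert C1 and give 24 directly, so both epimers converge.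

2. Step 5. The excess borane needed for the free carbinol may also hydroborate the internal alkyne, and transmetalation of the resulting borinate-bearing borane may be slow. The fallback sets out from 11 and comes back at 13, moving the coupling to a partner with neither hydroxyl nor alkyne. Commercial 2,2-dimethylpent-4-enenitrile F2 is hydroborated with 9-BBN (1.1 equiv, THF) to 5-(9-borabicyclo[3.3.1]nonan-9-yl)-2,2-dimethylpentanenitrile F3. This is coupled in the same flask with 11 (PdCl2(dppf), AsPh3, Cs2CO3, DMF/H2O, rt) to (6Z)-9-[(tert-butyldimethylsilyl)oxy]-2,2,6-trimethylnon-6-enenitrile F4. Reduction with i-Bu2AlH (toluene, −78 °C, then aqueous tartaric acid) should give (6Z)-9-[(tert-butyldimethylsilyl)oxy]-2,2,6-trimethylnon-6-enal F5. Addition of 2 gives rac-(9Z)-12-[(tert-butyldimethylsilyl)oxy]-5,5,9-trimethyldodec-9-en-2-yn-4-ol F6, Dess–Martin oxidation gives (9Z)-12-[(tert-butyldimethylsilyl)oxy]-5,5,9-trimethyldodec-9-en-2-yn-4-one F7, and transfer hydrogenation under the conditions of step 3 gives 13.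

3. Step 6. Hydroalumination of the hindered neopentylic carbinol may be incomplete, the alkenylalanate may be protonated before iodination (giving the iodine-free allylic alcohol), or over-reduction may occur. The fallback sets out from 13 and comes back at 15, replacing the hydride step by a catalytic trans-hydrosilylation. Treatment of 13 with Et3SiH and [Cp*Ru(MeCN)3]PF6 (2 mol %, CH2Cl2, 0 °C to rt) should add H and Si anti across the alkyne with silicon on the carbon distal to the hydroxyl. This gives (2Z,4S,9Z)-12-[(tert-butyldimethylsilyl)oxy]-5,5,9-trimethyl-2-(triethylsilyl)dodeca-2,9-dien-4-ol F8. Iododesilylation with N-iodosuccinimide in hexafluoroisopropanol at 0 °C, with retention of geometry, then gives 15.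

**Further compounds**

F1 | step 10 | (1R,2Z,4S,9Z)-4-[(tert-butyldimethylsilyl)oxy]-2,5,5,9-tetramethylcycloundeca-2,9-dien-1-ol | C/C1=C/C[C@@H](O)/C(C)=C\[C@H](O[Si](C)(C)C(C)(C)C)C(C)(C)CCC1
F2 | step 5 | 2,2-dimethylpent-4-enenitrile | C=CCC(C)(C)C#N
F3 | step 5 | 5-(9-borabicyclo[3.3.1]nonan-9-yl)-2,2-dimethylpentanenitrile | N#CC(C)(C)CCCB1C2CCCC1CCC2
F4 | step 5 | (6Z)-9-[(tert-butyldimethylsilyl)oxy]-2,2,6-trimethylnon-6-enenitrile | N#CC(C)(C)CCC/C(C)=C\CCO[Si](C)(C)C(C)(C)C
F5 | step 5 | (6Z)-9-[(tert-butyldimethylsilyl)oxy]-2,2,6-trimethylnon-6-enal | O=CC(C)(C)CCC/C(C)=C\CCO[Si](C)(C)C(C)(C)C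
F6 | step 5 | rac-(9Z)-12-[(tert-butyldimethylsilyl)oxy]-5,5,9-trimethyldodec-9-en-2-yn-4-ol | CC#CC(O)C(C)(C)CCC/C(C)=C\CCO[Si](C)(C)C(C)(C)C
F7 | step 5 | (9Z)-12-[(tert-butyldimethylsilyl)oxy]-5,5,9-trimethyldodec-9-en-2-yn-4-one | CC#CC(=O)C(C)(C)CCC/C(C)=C\CCO[Si](C)(C)C(C)(C)C
F8 | step 6 | (2Z,4S,9Z)-12-[(tert-butyldimethylsilyl)oxy]-5,5,9-trimethyl-2-(triethylsilyl)dodeca-2,9-dien-4-ol | C/C(=C/[C@H](O)C(C)(C)CCC/C(C)=C\CCO[Si](C)(C)C(C)(C)C)[Si](CC)(CC)CC
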